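**Retrosynthetic overview**

1. The butenolide ring is carried as a bought 3‑substituted furan and is re-formed last (singlet‑oxygen oxidation to the 5‑hydroxybutenolide, then NaBH4 reduction and relactonisation). The cyclohexene ring is bought with dihydro‑β‑ionone.
2. Key disconnection: the single bond between the alkene CH (C3 of the deca‑3,7‑diene chain) and the CH2 (C2) next to the carbinol carbon. It is made by an enantioselective palladium‑catalysed three‑component conjunctive cross‑coupling of a (Z)‑alkenyl bromide, vinylmagnesium bromide and a 3‑furylboronic ester, followed by C–B oxidation in the same flask.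
3. Enabling feature: the carbinol carbon C1 lies between C4 of the butenolide ring (an sp2 ring carbon, carried as C3 of a furan, which can migrate from boron) and a CH2 bonded to the sp2 CH of the trisubstituted alkene. This Ar–CH(O)–CH2–C(sp2) array is what a vinylboron ate complex delivers.
4. The (Z)‑alkenyl bromide comes from a C16 homoallylic Grignard reagent and propargyl alcohol (copper‑catalysed anti‑carbomagnesiation, then bromination). The C16 bromide comes from dihydro‑β‑ionone (terminal alkyne, zirconium‑catalysed methylalumination, ethylene oxide).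
5. Ring order: cyclohexene (bought), furan (bought), butenolide from the furan in steps 8 and 9.

Key step: step 6

Remark: the sense of induction of the MandyPhos–palladium catalyst is assigned by analogy with aryl‑migrating conjunctive couplings; the ligand antipode that gives the (R)‑boronate 17 is meant and is written as (Sp,Sp) throughout.

**Route**

Step 1
Reactants: 1 dihydro‑β‑ionone [4‑(2,6,6‑trimethylcyclohex‑1‑en‑1‑yl)butan‑2‑one]
Product: 3 2‑(but‑3‑yn‑1‑yl)‑1,3,3‑trimethylcyclohex‑1‑ene, via diethyl enol phosphate 2 (not isolated)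
Conditions: LiN(iPr)2 (1.05 equiv), THF, −78 °C; ClP(O)(OEt)2, −78 °C → rt; then LiN(iPr)2 (2.3 equiv), THF, −78 °C → rt; aq. NH4Cl
Reagents that add atoms: none
Why: Kinetic deprotonation at the methyl group gives the terminal enolate, and its enol phosphate undergoes base‑induced elimination to the terminal alkyne (methyl ketone to alkyne conversion through an enol phosphate), leaving the tetrasubstituted ring alkene untouched.

Step 2
Reactants: 3 2‑(but‑3‑yn‑1‑yl)‑1,3,3‑trimethylcyclohex‑1‑ene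
Product: 6 (E)‑4‑methyl‑6‑(2,6,6‑trimethylcyclohex‑1‑en‑1‑yl)hex‑3‑en‑1‑ol, via alkenyldimethylalane 4 (not isolated), via lithium alkenyl(butyl)dimethylalanate 5 (not isolated)
Conditions: Me3Al (2 equiv), Cp2ZrCl2 (0.2 equiv), ClCH2CH2Cl, rt; then n‑BuLi, THF/hexane, −30 °C; ethylene oxide, −30 °C → rt; aq. HCl
Reagents that add atoms: trimethylaluminium C[Al](C)C; ethylene oxide C1CO1
Why: Zirconium‑catalysed syn‑methylalumination of the terminal alkyne (Negishi carboalumination) places aluminium on the terminal carbon cis to the new methyl group, and the derived alanate opens ethylene oxide with retention at the alkenyl carbon, which fixes the E‑trisubstituted alkene.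

Step 3
Reactants: 6 (E)‑4‑methyl‑6‑(2,6,6‑trimethylcyclohex‑1‑en‑1‑yl)hex‑3‑en‑1‑ol
Product: 7 2‑[(E)‑6‑bromo‑3‑methylhex‑3‑en‑1‑yl]‑1,3,3‑trimethylcyclohex‑1‑ene
Conditions: CBr4, PPh3, CH2Cl2, 0 °C
Reagents that add atoms: carbon tetrabromide BrC(Br)(Br)Br
Why: The Appel reaction converts the primary alcohol into the bromide under neutral conditions that should leave both alkenes and their geometry unchanged.

Step 4
Reactants: 7 2‑[(E)‑6‑bromo‑3‑methylhex‑3‑en‑1‑yl]‑1,3,3‑trimethylcyclohex‑1‑ene; 8 propargyl alcohol (prop‑2‑yn‑1‑ol)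
Product: 12 (Z)‑3‑bromo‑2‑[(E)‑4‑methyl‑6‑(2,6,6‑trimethylcyclohex‑1‑en‑1‑yl)hex‑3‑en‑1‑yl]prop‑2‑en‑1‑ol, via homoallylic Grignard reagent 9 (not isolated), via chloromagnesium prop‑2‑yn‑1‑olate 10 (not isolated), via cyclic alkenylmagnesium alkoxide 11 (not isolated)
Conditions: 7, Mg turnings, THF, rt; separately 8, iPrMgCl (1.0 equiv), THF, 0 °C; combine, CuI (15 mol%), THF/Et2O, rt → 40 °C; then BrCl2C–CCl2Br, −40 → 0 °C; aq. NH4Cl
Reagents that add atoms: 1,2‑dibromo‑1,1,2,2‑tetrachloroethane ClC(Cl)(Br)C(Cl)(Cl)Br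
Why: Copper‑catalysed anti‑carbomagnesiation of the propargylic alkoxide delivers the alkyl group to C2 and magnesium to C3 inside a five‑membered oxamagnesacycle, so electrophilic bromination of the C–Mg bond with retention should place bromine cis to CH2OH (Z).

Step 5
Reactants: 12 (Z)‑3‑bromo‑2‑[(E)‑4‑methyl‑6‑(2,6,6‑trimethylcyclohex‑1‑en‑1‑yl)hex‑3‑en‑1‑yl]prop‑2‑en‑1‑ol
Product: 13 tert‑butyl({(Z)‑3‑bromo‑2‑[(E)‑4‑methyl‑6‑(2,6,6‑trimethylcyclohex‑1‑en‑1‑yl)hex‑3‑en‑1‑yl]prop‑2‑en‑1‑yl}oxy)dimethylsilane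
Conditions: TBSCl, imidazole, DMF, rt
Reagents that add atoms: tert‑butyldimethylsilyl chloride CC(C)(C)[Si](C)(C)Cl
Why: Standard silylation of the primary allylic alcohol removes the acidic proton that would otherwise quench the boron ate complex of the next step.

Step 6
Reactants: 13 the silyl ether of step 5; 14 2‑(furan‑3‑yl)‑4,4,5,5‑tetramethyl‑1,3,2‑dioxaborolane; 15 vinylmagnesium bromide
Product: 18 (1R,3Z,7E)‑4‑{[(tert‑butyldimethylsilyl)oxy]methyl}‑1‑(furan‑3‑yl)‑8‑methyl‑10‑(2,6,6‑trimethylcyclohex‑1‑en‑1‑yl)deca‑3,7‑dien‑1‑ol, via furyl(vinyl)boron ate complex 16 (not isolated), via secondary pinacol boronic ester 17 (not isolated)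
Conditions: 14, 15 (1.0 equiv), THF, 0 °C → rt; NaOTf (2 equiv); then 13, Pd(OAc)2 (2 mol%), (Sp,Sp)‑MandyPhos [1,1′‑bis(diarylphosphino)‑2,2′‑bis(α‑dimethylaminobenzyl)ferrocene, aryl = 3,5‑dimethyl‑4‑methoxyphenyl] (2.4 mol%), THF/DMSO, 40 → 60 °C; then 3 M NaOH, 30% H2O2, 0 °C → rt
Reagents that add atoms: hydrogen peroxide OO
Why: Vinylmagnesium bromide adds to the 3‑furylboronic ester to give a four‑coordinate boron ate complex, the alkenyl bromide adds oxidatively to zerovalent palladium, and once NaOTf has taken up the bromide the cationic divalent alkenylpalladium binds the vinyl group and triggers a 1,2‑metalate shift in which the 3‑furyl group migrates from boron to the α‑carbon anti to palladium while the β‑carbon becomes bonded to palladium; reductive elimination then joins that CH2 to the alkene CH. The closest known reaction type is the palladium‑catalysed enantioselective three‑component conjunctive cross‑coupling of vinylboron ate complexes with aryl or alkenyl electrophiles. No ring is closed. The new stereocentre (the boron‑bearing carbon, later the carbinol carbon) is set under catalyst control by the planar‑chiral bisphosphine during the metalate shift and is carried into the alcohol by stereoretentive C–B oxidation with alkaline peroxide. The step needs the metalate shift to outrun direct transfer of furyl or vinyl from boron to palladium (Suzuki–Miyaura pathway), which the wide‑bite‑angle ligand and the halide‑free cationic palladium should secure, and it needs the Z geometry to be kept, which oxidative addition and reductive elimination at an alkenyl carbon do; the silyl ether keeps the allylic oxygen from interfering.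

Step 7
Reactants: 18 the furyl carbinol silyl ether of step 6
Product: 19 (1R,3Z,7E)‑1‑(furan‑3‑yl)‑4‑(hydroxymethyl)‑8‑methyl‑10‑(2,6,6‑trimethylcyclohex‑1‑en‑1‑yl)deca‑3,7‑dien‑1‑ol
Conditions: Bu4NF, THF, 0 °C → rt
Reagents that add atoms: none
Why: Fluoride‑mediated desilylation frees the primary allylic alcohol while the furan, the alkenes and the carbinol stereocentre are inert.

Step 8
Reactants: 19 the furyl diol of step 7
Product: 21 5‑hydroxy‑4‑[(1R,3Z,7E)‑1‑hydroxy‑4‑(hydroxymethyl)‑8‑methyl‑10‑(2,6,6‑trimethylcyclohex‑1‑en‑1‑yl)deca‑3,7‑dien‑1‑yl]furan‑2(5H)‑one (both C5 epimers), via furan endoperoxide 20 (not isolated)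
Conditions: O2, hν (visible), tetraphenylporphyrin (cat.), iPr2NEt, CH2Cl2, −78 °C; then warm, aq. oxalic acid
Reagents that add atoms: oxygen O=O
Why: Singlet oxygen is expected to add across the furan ([4+2] cycloaddition) faster than it reacts with the alkenes at −78 °C, and the hindered amine should remove the less shielded bridgehead hydrogen of the endoperoxide (Kornblum–DeLaMare‑type fragmentation), which puts the carbonyl remote from the side chain and the hemiacetal carbon next to it.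

Step 9
Reactants: 21 the 5‑hydroxybutenolide of step 8
Product: 22 4‑[(1R,3Z,7E)‑1‑hydroxy‑4‑(hydroxymethyl)‑8‑methyl‑10‑(2,6,6‑trimethylcyclohex‑1‑en‑1‑yl)deca‑3,7‑dien‑1‑yl]furan‑2(5H)‑one
Conditions: NaBH4, EtOH, 0 °C; then 1 M HCl to pH 2, rt
Reagents that add atoms: none
Why: The 5‑hydroxybutenolide reacts through its ring‑opened (Z)‑aldehyde carboxylate, borohydride reduces the aldehyde, and the cis γ‑hydroxy acid relactonises on acidification to the 4‑substituted furan‑2(5H)‑one without touching the carbinol stereocentre.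

**Compound list**

1 | dihydro‑β‑ionone, 4‑(2,6,6‑trimethylcyclohex‑1‑en‑1‑yl)butan‑2‑one | CC1=C(CCC(C)=O)C(C)(C)CCC1 | starting material
2 | diethyl 4‑(2,6,6‑trimethylcyclohex‑1‑en‑1‑yl)but‑1‑en‑2‑yl phosphate | CC1=C(CCC(=C)OP(=O)(OCC)OCC)C(C)(C)CCC1 | intermediate
3 | 2‑(but‑3‑yn‑1‑yl)‑1,3,3‑trimethylcyclohex‑1‑ene | CC1=C(CCC#C)C(C)(C)CCC1 | intermediate
4 | dimethyl[(E)‑2‑methyl‑4‑(2,6,6‑trimethylcyclohex‑1‑en‑1‑yl)but‑1‑en‑1‑yl]alane | CC1=C(CC/C(C)=C/[Al](C)C)C(C)(C)CCC1 | intermediate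
5 | lithium butyl(dimethyl)[(E)‑2‑methyl‑4‑(2,6,6‑trimethylcyclohex‑1‑en‑1‑yl)but‑1‑en‑1‑yl]alanate | [Li+].CCCC[Al-](C)(C)/C=C(\C)CCC1=C(C)CCCC1(C)C | intermediate
6 | (E)‑4‑methyl‑6‑(2,6,6‑trimethylcyclohex‑1‑en‑1‑yl)hex‑3‑en‑1‑ol | CC1=C(CC/C(C)=C/CCO)C(C)(C)CCC1 | intermediate
7 | 2‑[(E)‑6‑bromo‑3‑methylhex‑3‑en‑1‑yl]‑1,3,3‑trimethylcyclohex‑1‑ene | CC1=C(CC/C(C)=C/CCBr)C(C)(C)CCC1 | intermediate
8 | propargyl alcohol | C#CCO | starting material
9 | [(E)‑4‑methyl‑6‑(2,6,6‑trimethylcyclohex‑1‑en‑1‑yl)hex‑3‑en‑1‑yl]magnesium bromide | CC1=C(CC/C(C)=C/CC[Mg]Br)C(C)(C)CCC1 | intermediate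
10 | chloromagnesium prop‑2‑yn‑1‑olate | C#CCO[Mg]Cl | intermediate
11 | 4‑[(E)‑4‑methyl‑6‑(2,6,6‑trimethylcyclohex‑1‑en‑1‑yl)hex‑3‑en‑1‑yl]‑2,5‑dihydro‑1,2‑oxamagnesole | CC1=C(CC/C(C)=C/CCC2=C[Mg]OC2)C(C)(C)CCC1 | intermediate
12 | (Z)‑3‑bromo‑2‑[(E)‑4‑methyl‑6‑(2,6,6‑trimethylcyclohex‑1‑en‑1‑yl)hex‑3‑en‑1‑yl]prop‑2‑en‑1‑ol | CC1=C(CC/C(C)=C/CC/C(=C/Br)CO)C(C)(C)CCC1 | intermediate
13 | tert‑butyl({(Z)‑3‑bromo‑2‑[(E)‑4‑methyl‑6‑(2,6,6‑trimethylcyclohex‑1‑en‑1‑yl)hex‑3‑en‑1‑yl]prop‑2‑en‑1‑yl}oxy)dimethylsilane | CC1=C(CC/C(C)=C/CC/C(=C/Br)CO[Si](C)(C)C(C)(C)C)C(C)(C)CCC1 | intermediate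
14 | 2‑(furan‑3‑yl)‑4,4,5,5‑tetramethyl‑1,3,2‑dioxaborolane | CC1(C)OB(OC1(C)C)c1ccoc1 | starting material
15 | vinylmagnesium bromide | C=C[Mg]Br | starting material
16 | bromomagnesium ethenyl(furan‑3‑yl)(pinacolato)borate | C=C[B-]1(OC(C)(C)C(C)(C)O1)c1ccoc1.[Mg+]Br | intermediate
17 | 2‑[(1R,3Z,7E)‑4‑{[(tert‑butyldimethylsilyl)oxy]methyl}‑1‑(furan‑3‑yl)‑8‑methyl‑10‑(2,6,6‑trimethylcyclohex‑1‑en‑1‑yl)deca‑3,7‑dien‑1‑yl]‑4,4,5,5‑tetramethyl‑1,3,2‑dioxaborolane | CC1=C(CC/C(C)=C/CC/C(=C/C[C@@H](B2OC(C)(C)C(C)(C)O2)c2ccoc2)CO[Si](C)(C)C(C)(C)C)C(C)(C)CCC1 | intermediate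
18 | (1R,3Z,7E)‑4‑{[(tert‑butyldimethylsilyl)oxy]methyl}‑1‑(furan‑3‑yl)‑8‑methyl‑10‑(2,6,6‑trimethylcyclohex‑1‑en‑1‑yl)deca‑3,7‑dien‑1‑ol | CC1=C(CC/C(C)=C/CC/C(=C/C[C@@H](O)c2ccoc2)CO[Si](C)(C)C(C)(C)C)C(C)(C)CCC1 | intermediate
19 | (1R,3Z,7E)‑1‑(furan‑3‑yl)‑4‑(hydroxymethyl)‑8‑methyl‑10‑(2,6,6‑trimethylcyclohex‑1‑en‑1‑yl)deca‑3,7‑dien‑1‑ol | CC1=C(CC/C(C)=C/CC/C(=C/C[C@@H](O)c2ccoc2)CO)C(C)(C)CCC1 | intermediate
20 | 2,3,7‑trioxabicyclo[2.2.1]hept‑5‑ene (furan endoperoxide) carrying the (1R,3Z,7E) side chain at C5 | CC1=C(CC/C(C)=C/CC/C(=C/C[C@@H](O)C2=CC3OOC2O3)CO)C(C)(C)CCC1 | intermediate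
21 | 5‑hydroxy‑4‑[(1R,3Z,7E)‑1‑hydroxy‑4‑(hydroxymethyl)‑8‑methyl‑10‑(2,6,6‑trimethylcyclohex‑1‑en‑1‑yl)deca‑3,7‑dien‑1‑yl]furan‑2(5H)‑one | CC1=C(CC/C(C)=C/CC/C(=C/C[C@@H](O)C2=CC(=O)OC2O)CO)C(C)(C)CCC1 | intermediate
22 | 4‑[(1R,3Z,7E)‑1‑hydroxy‑4‑(hydroxymethyl)‑8‑methyl‑10‑(2,6,6‑trimethylcyclohex‑1‑en‑1‑yl)deca‑3,7‑dien‑1‑yl]furan‑2(5H)‑one | CC1=C(CC/C(C)=C/CC/C(=C/C[C@@H](O)C2=CC(=O)OC2)CO)C(C)(C)CCC1 | target

**Step count and risks**

Total steps: 9. Longest linear sequence: 9 steps (1 → 22).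

Step 6 is the most likely to fail. Direct transfer of the furyl or vinyl group from boron to palladium may outrun the metalate shift, residual halide may inhibit the catalyst, or facial control in the shift may be poor. The fallback sets out from 13 and forms the same bond with reversed polarity. Palladium‑catalysed α‑alkenylation of the lithium enolate of commercially available 3‑acetylfuran with 13 (Pd2(dba)3, a bulky monophosphine, LiN(SiMe3)2, toluene) would give the β,γ‑unsaturated ketone (3Z,7E)‑4‑{[(tert‑butyldimethylsilyl)oxy]methyl}‑1‑(furan‑3‑yl)‑8‑methyl‑10‑(2,6,6‑trimethylcyclohex‑1‑en‑1‑yl)deca‑3,7‑dien‑1‑one F1. Noyori asymmetric transfer hydrogenation of this heteroaryl ketone (RuCl[(R,R)‑TsDPEN](p‑cymene), HCO2H/Et3N) would give the (R)‑alcohol and comes back to the route at 18.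

Step 8 is next. The ene reaction of singlet oxygen at the tetrasubstituted ring alkene may compete with furan cycloaddition, or proton abstraction may occur at the wrong bridgehead and give the regioisomeric hydroxybutenolide. The fallback sets out from 18 and avoids photooxygenation. Silylation of the secondary alcohol (TBSOTf, 2,6‑lutidine) would give the bis(silyl) ether tert‑butyl{[(1R,3Z,7E)‑4‑{[(tert‑butyldimethylsilyl)oxy]methyl}‑1‑(furan‑3‑yl)‑8‑methyl‑10‑(2,6,6‑trimethylcyclohex‑1‑en‑1‑yl)deca‑3,7‑dien‑1‑yl]oxy}dimethylsilane F2. Lithiation with sec‑BuLi in THF at −78 °C is expected to go to the furan α‑carbon remote from the bulky silyloxy branch and give the 5‑lithiofuran F3. Trapping with B(OMe)3 would give the lithium trimethoxy(furyl)borate F4, and oxidation with H2O2/AcOH would convert it through the 2‑hydroxyfuran tautomer into the bis(silyl) ether of the target butenolide F5. HF·pyridine in THF would remove both silyl groups and comes back to the route at 22.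

Step 4 is third. Deprotonation of the terminal alkyne may consume the valuable Grignard reagent, or carbomagnesiation with the long primary alkyl group may be sluggish. The fallback sets out from 3 and 8, carries out the carbomagnesiation with a cheap Grignard reagent in excess and joins the two halves by cross‑coupling. The alkenylalane 4 from 3 is quenched with iodine to give 2‑[(E)‑4‑iodo‑3‑methylbut‑3‑en‑1‑yl]‑1,3,3‑trimethylcyclohex‑1‑ene F6. Separately, 8 with excess 15 and CuI would give the cyclic alkenylmagnesium alkoxide 4‑ethenyl‑2,5‑dihydro‑1,2‑oxamagnesole F7, which is brominated with BrCl2C–CCl2Br to (Z)‑2‑(bromomethylidene)but‑3‑en‑1‑ol F8 and silylated (TBSCl, imidazole) to tert‑butyl{[(Z)‑2‑(bromomethylidene)but‑3‑en‑1‑yl]oxy}dimethylsilane F9. Hydroboration of the terminal vinyl group with 9‑BBN would give 9‑[(Z)‑4‑bromo‑3‑{[(tert‑butyldimethylsilyl)oxy]methyl}but‑3‑en‑1‑yl]‑9‑borabicyclo[3.3.1]nonane F10. A B‑alkyl Suzuki–Miyaura coupling of F10 with F6 (PdCl2(dppf), Cs2CO3, DMF/THF/H2O, rt) should take place at the C–I bond, leave the hindered C–Br bond, and come back to the route at 13.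

**Further compounds**

F1 | step 6 | (3Z,7E)‑4‑{[(tert‑butyldimethylsilyl)oxy]methyl}‑1‑(furan‑3‑yl)‑8‑methyl‑10‑(2,6,6‑trimethylcyclohex‑1‑en‑1‑yl)deca‑3,7‑dien‑1‑one | CC1=C(CC/C(C)=C/CC/C(=C/CC(=O)c2ccoc2)CO[Si](C)(C)C(C)(C)C)C(C)(C)CCC1
F2 | step 8 | tert‑butyl{[(1R,3Z,7E)‑4‑{[(tert‑butyldimethylsilyl)oxy]methyl}‑1‑(furan‑3‑yl)‑8‑methyl‑10‑(2,6,6‑trimethylcyclohex‑1‑en‑1‑yl)deca‑3,7‑dien‑1‑yl]oxy}dimethylsilane | CC1=C(CC/C(C)=C/CC/C(=C/C[C@@H](O[Si](C)(C)C(C)(C)C)c2ccoc2)CO[Si](C)(C)C(C)(C)C)C(C)(C)CCC1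
F3 | step 8 | 5‑lithiofuran derived from F2 (lithium on the furan α‑carbon remote from the side chain) | CC1=C(CC/C(C)=C/CC/C(=C/C[C@@H](O[Si](C)(C)C(C)(C)C)c2cc([Li])oc2)CO[Si](C)(C)C(C)(C)C)C(C)(C)CCC1
F4 | step 8 | lithium trimethoxy(furyl)borate derived from F3 | CC1=C(CC/C(C)=C/CC/C(=C/C[C@@H](O[Si](C)(C)C(C)(C)C)c2cc([B-](OC)(OC)OC)oc2)CO[Si](C)(C)C(C)(C)C)C(C)(C)CCC1.[Li+]
F5 | step 8 | bis(tert‑butyldimethylsilyl) ether of 22 | CC1=C(CC/C(C)=C/CC/C(=C/C[C@@H](O[Si](C)(C)C(C)(C)C)C2=CC(=O)OC2)CO[Si](C)(C)C(C)(C)C)C(C)(C)CCC1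
F6 | step 4 | 2‑[(E)‑4‑iodo‑3‑methylbut‑3‑en‑1‑yl]‑1,3,3‑trimethylcyclohex‑1‑ene | CC1=C(CC/C(C)=C/I)C(C)(C)CCC1
F7 | step 4 | 4‑ethenyl‑2,5‑dihydro‑1,2‑oxamagnesole | C=CC1=C[Mg]OC1
F8 | step 4 | (Z)‑2‑(bromomethylidene)but‑3‑en‑1‑ol | C=C/C(=C/Br)CO
F9 | step 4 | tert‑butyl{[(Z)‑2‑(bromomethylidene)but‑3‑en‑1‑yl]oxy}dimethylsilane | C=C/C(=C/Br)CO[Si](C)(C)C(C)(C)C
F10 | step 4 | 9‑[(Z)‑4‑bromo‑3‑{[(tert‑butyldimethylsilyl)oxy]methyl}but‑3‑en‑1‑yl]‑9‑borabicyclo[3.3.1]nonane | Br/C=C(\CO[Si](C)(C)C(C)(C)C)CCB1C2CCCC1CCC2
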